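Time buys less and less in the west run: electrophile stands at 58 % after 25.0 min, 51 % after 40.0 min and 40 % after 80.0 min. Alpha looks nearly the same, with 0.0550 M of nucleophile against 0.046 M on the same 0.050 M of electrophile, but it runs for 2.0 h.

| setting | west | north-east | south-west | alpha | theta | gamma |
|---|---|---|---|---|---|---|
| electrophile | 0.050 M | 0.050 M | 0.050 M | 0.050 M | 0.050 M | 0.050 M |
| nucleophile | 0.046 M | 0.068 M | 0.087 M | 0.0550 M | 0.0720 M | 0.0930 M |
| remark | run made earlier | run made earlier | run made earlier |  |  |  |
| time |  |  |  | 2.0 h | 2.0 h | 2.0 h |

| run | time / min | electrophile / % | target / % |
|---|---|---|---|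
| west | 6.00 | 87 | 7 |
| west | 12.0 | 73 | 6 |
| west | 25.0 | 58 | 4 |
| west | 40.0 | 51 | 3 |
| west | 80.0 | 40 | 3 |
| north-east | 15.0 | 64 | 6 |
| north-east | 30.0 | 45 | 5 |
| north-east | 50.0 | 36 | 3 |
| north-east | 60.0 | 28 | 1 |
| north-east | 80.0 | 27 | 0 |
| south-west | 15.0 | 54 | 8 |
| south-west | 30.0 | 36 | 5 |
| south-west | 50.0 | 24 | 5 |
| south-west | 60.0 | 21 | 3 |
| south-west | 80.0 | 16 | 1 |

(readings scatter by 1.5 percentage points)

1. part of the electrophile that has reacted at the end, alpha
2. part of the electrophile that has reacted at the end, theta
3. part of the electrophile that has reacted at the end, gamma
4. what raising the concentration of nucleophile from its lowest to its highest value here does to the part of the electrophile that has reacted (changes below 5 percentage points count as none) (it rises / no change / it falls)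

- percentages count the electrophile that a species holds: one side product counts as two
- the numbers in the tables scatter with a standard deviation of 1.5 percentage points
- on the list of suspects stand: electrophile + nucleophile <-> acid set free + target; nucleophile + acid set free <-> protonated nucleophile; electrophile + target -> side product; 2 nucleophile -> homo dimer

On the suspected steps, one electrophile and one nucleophile give target and acid set free, a second electrophile eats the target, and the acid takes a second nucleophile. Target reads just 3 % at the end of the west run, so these steps seem to go together, at a price of one nucleophile per electrophile. The homo dimer adds to that price. Its rate goes with c(nucleophile) squared and the main step's with c(nucleophile) times c(electrophile), so in their ratio time drops out and c(nucleophile)/c(electrophile) remains.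

The price of a flask is therefore expected to be one plus a constant times the charged c(nucleophile)/c(electrophile). Taking the last west reading as the end of that run, nucleophile charged over electrophile reacted reads 1.53. That gives 0.580 for the constant, the dimer surcharge. The north-east and south-west runs read 0.635 and 0.616.

Alpha's price is then 1.64, so its nucleophile pays for 67.2 % of its electrophile, more than the west run's 60.0 %, with alpha's extra time not counted. The forecast stands at 71 %, above this reckoning, then 81 % and 89 %, and for the trend says it rises, with the words “More nucleophile clearly raises conversion”.

The flasks give 70.9 %, 80.5 % and 88.0 %: it rises, by 17 percentage points.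

    electrophile + nucleophile ⇌ acid set free + target (K = 1.30, k = 0.450 L mol⁻¹ min⁻¹)
    nucleophile + acid set free ⇌ protonated nucleophile, settled at all times (K = 51000 L mol⁻¹)
    electrophile + target → side product (k = 4.20 L mol⁻¹ min⁻¹)
    2 nucleophile → homo dimer (k = 0.300 L mol⁻¹ min⁻¹)

Alpha keeps 4.3 % of its nucleophile free at 2.00 h, and its price comes to 1.55, below the 1.64 carried over. The difference in nucleophile may be called the main reason for the gap between gamma and alpha: gamma set to alpha's nucleophile reaches 70.9 % instead of 88.0 %. One more flask is like gamma but holds 0.20 M of electrophile, and there the surcharge gives a reckoned price of 1.27, hence a reckoned 36.6 % reacted. That flask reaches 41.4 %, with nucleophile, its limiting reagent, down to 0.236 % of its charge.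

The numbers in the tables stem from a simulated flask for substances that don't exist.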